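**Plan**

- Retrosynthesis: the five aryl O–Me bonds and the benzylic C=O of a diaryl ketone are removed first. The central benzene ring (C1 phenethyl, C2/C6 benzyl, C3/C5 oxygen, C4 H) is then cut at C1–C2 and C3–C4.
- Enabling feature: C4–C5(O)–C6–C1 of that ring, already carrying the oxygen, the aroyl carbon and the phenethyl chain, are C3–C6 of a 4-methoxy-5-aroyl-6-phenethyl-2-pyrone. C2–C3(O) are the two alkene carbons of the dimethyl ketene acetal of a 3-arylpropanoate.
- Pyrone branch: Claisen condensation gives a 1,3-diketone, malonyl dichloride closes the 2-pyrone ring, and O-methylation follows.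
- Dienophile branch: Pinner reaction of the arylpropanenitrile, orthoester formation, then loss of methanol to the ketene acetal.
- Union: cycloaddition, extrusion of carbon dioxide and loss of methanol build the central benzene ring. Ionic hydrogenation of the ketone and global demethylation finish the synthesis.
- Stereochemistry: the target has no stereocentre; the sp3 centres formed transiently in the key step vanish on aromatisation.

Key step: step 7

Assumption: in the malonyl dichloride condensation the enol oxygen of the aliphatic ketone, not that of the anisoyl ketone, is taken to close the lactone; the opposite outcome is covered among the fallbacks.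

**Route**

Step 1
Reactants: 1 4'-methoxyacetophenone; 2 methyl 3-(4-methoxyphenyl)propanoate
Product: 3 1,5-bis(4-methoxyphenyl)pentane-1,3-dione
Conditions: NaH (2.5 equiv), THF, 0 °C to reflux; then 1 M HCl
Reagents that add atoms: none
Why: Crossed Claisen condensation, in which the more acidic methyl ketone is deprotonated in preference to the ester, its enolate is acylated by 2, and irreversible deprotonation of the 1,3-diketone drives the reaction to completion.

Step 2
Reactants: 3 1,5-bis(4-methoxyphenyl)pentane-1,3-dione; 4 malonyl dichloride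
Product: 6 4-hydroxy-5-(4-methoxybenzoyl)-6-[2-(4-methoxyphenyl)ethyl]-2H-pyran-2-one, via triketo acid chloride 5 (not isolated)
Conditions: CH2(COCl)2 (1.3 equiv), ClCH2CH2Cl, 20 to 60 °C, N2 sweep
Reagents that add atoms: none
Why: The known condensation of malonyl dichloride with 1,3-dicarbonyl compounds should C-acylate the central carbon of the enolised diketone to give 5, after which the enol oxygen of the aliphatic ketone closes the 4-hydroxy-2-pyrone by 6-exo-trig attack on the second acid chloride, the anisoyl carbonyl being a poorly enolised vinylogous ester that is expected to remain a ketone.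

Step 3
Reactants: 6 4-hydroxy-5-(4-methoxybenzoyl)-6-[2-(4-methoxyphenyl)ethyl]-2H-pyran-2-one
Product: 7 4-methoxy-5-(4-methoxybenzoyl)-6-[2-(4-methoxyphenyl)ethyl]-2H-pyran-2-one
Conditions: Me2SO4 (1.3 equiv), K2CO3, acetone, reflux
Reagents that add atoms: dimethyl sulfate, COS(=O)(=O)OC
Why: O-alkylation of the acidic vinylogous carboxylic acid under Williamson-type conditions, which for 4-hydroxy-2-pyrones is the standard way to the 4-methoxy-2-pyrone and not the isomeric 2-methoxy-4-pyrone.

Step 4
Reactants: 8 3-(4-methoxyphenyl)propanenitrile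
Product: 9 methyl 3-(4-methoxyphenyl)propanimidate hydrochloride
Conditions: HCl (g), MeOH (1.1 equiv), Et2O, 0 °C
Reagents that add atoms: methanol, CO; hydrogen chloride, Cl
Why: Pinner reaction, in which the protonated nitrile is attacked by methanol and the imidate salt should crystallise from ether, which protects it from further reaction.

Step 5
Reactants: 9 methyl 3-(4-methoxyphenyl)propanimidate hydrochloride
Product: 10 1-methoxy-4-(3,3,3-trimethoxypropyl)benzene
Conditions: MeOH (excess), hexane, 25 °C, 48 h; filter off NH4Cl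
Reagents that add atoms: methanol, CO
Why: Alcoholysis of the imidate salt (the orthoester stage of the Pinner synthesis), in which two molecules of methanol displace ammonia as insoluble ammonium chloride at a temperature low enough to avoid collapse of the salt to the amide.

Step 6
Reactants: 10 1-methoxy-4-(3,3,3-trimethoxypropyl)benzene
Product: 11 1-(3,3-dimethoxyprop-2-en-1-yl)-4-methoxybenzene
Conditions: Al(OtBu)3 (0.2 equiv), neat, 180–200 °C, MeOH distilled off; then Kugelrohr distillation
Reagents that add atoms: none
Why: Aluminium-alkoxide-promoted dealcoholation of an orthoester, in which the Lewis acid abstracts one methoxide to give a dimethoxycarbenium ion that loses the adjacent proton, while removal of methanol by distillation pulls the equilibrium to the ketene acetal.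

Step 7
Reactants: 7 4-methoxy-5-(4-methoxybenzoyl)-6-[2-(4-methoxyphenyl)ethyl]-2H-pyran-2-one; 11 1-(3,3-dimethoxyprop-2-en-1-yl)-4-methoxybenzene
Product: 14 {2,4-dimethoxy-5-(4-methoxybenzyl)-6-[2-(4-methoxyphenyl)ethyl]phenyl}(4-methoxyphenyl)methanone, via bridged lactone adduct 12 (not isolated), via dimethoxycyclohexadiene 13 (not isolated)
Conditions: 11 (3 equiv), PhMe, 150 °C, sealed tube, 48 h
Reagents that add atoms: none
Why: The electron-rich ketene acetal 11 and the acceptor-substituted pyrone 7 should combine in an inverse-electron-demand Diels–Alder reaction (strongly asynchronous, possibly stepwise through a zwitterion) in which the nucleophilic CH carbon of 11 bonds to pyrone C6 and the acetal carbon to pyrone C3, giving the bridged lactone 12. Retro-Diels–Alder loss of carbon dioxide from 12 gives the cyclohexadiene 13, whose geminal dimethoxy carbon lies next to the benzyl-bearing CH, so 1,2-elimination of methanol aromatises it to 14. The closest known reaction type is the cycloaddition of 3- and 5-acyl- or alkoxycarbonyl-2-pyrones with ketene acetals, which gives alkoxybenzenes after loss of carbon dioxide and alcohol. The new benzene ring is closed by an intermolecular [4+2] annulation that forms both ring bonds in one operation, so no chain-cyclisation mode applies; the ring consists of pyrone C3–C6 and the two alkene carbons of 11. No stereocentre survives, because the three sp3 centres of 12 and the one of 13 are destroyed by the extrusion and the elimination, so endo/exo and facial selectivity do not matter. The step needs regioselectivity only, and this is secured from both ends: C6 is the terminus conjugated with the 5-aroyl and the lactone carbonyl, whereas C3 is the electron-rich β-carbon of the 4-methoxy enol ether and therefore pairs with the electrophilic acetal carbon.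

Step 8
Reactants: 14 {2,4-dimethoxy-5-(4-methoxybenzyl)-6-[2-(4-methoxyphenyl)ethyl]phenyl}(4-methoxyphenyl)methanone
Product: 15 1,5-dimethoxy-2,4-bis(4-methoxybenzyl)-3-[2-(4-methoxyphenyl)ethyl]benzene
Conditions: Et3SiH (5 equiv), CF3CO2H, CH2Cl2, 0 to 25 °C
Reagents that add atoms: none
Why: Ionic hydrogenation, in which the protonated anisyl ketone accepts hydride from the silane, the resulting carbinol ionises to a doubly aryl-stabilised diarylmethyl cation, and a second hydride transfer gives the methylene group, the excess of silane being meant to outrun Friedel–Crafts capture of the cation.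

Step 9
Reactants: 15 1,5-dimethoxy-2,4-bis(4-methoxybenzyl)-3-[2-(4-methoxyphenyl)ethyl]benzene
Product: 16 4,6-bis(4-hydroxybenzyl)-5-[2-(4-hydroxyphenyl)ethyl]benzene-1,3-diol (CNP0326726.0)
Conditions: BBr3 (8 equiv), CH2Cl2, −78 to 25 °C; then MeOH, H2O
Reagents that add atoms: none
Why: Lewis-acid-mediated dealkylation of aryl methyl ethers, in which BBr3 coordinates each ether oxygen and bromide attacks the methyl group, so that hydrolysis of the aryl borates frees all five phenols while the diarylmethane and bibenzyl C–C bonds stay untouched at low temperature.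

**Compound list**

1 | 4'-methoxyacetophenone | CC(=O)c1ccc(OC)cc1 | starting material
2 | methyl 3-(4-methoxyphenyl)propanoate | COC(=O)CCc1ccc(OC)cc1 | starting material
3 | 1,5-bis(4-methoxyphenyl)pentane-1,3-dione | COc1ccc(CCC(=O)CC(=O)c2ccc(OC)cc2)cc1 | intermediate
4 | malonyl dichloride | O=C(Cl)CC(=O)Cl | starting material
5 | 4-(4-methoxybenzoyl)-7-(4-methoxyphenyl)-3,5-dioxoheptanoyl chloride (not isolated) | COc1ccc(CCC(=O)C(C(=O)CC(=O)Cl)C(=O)c2ccc(OC)cc2)cc1 | intermediate
6 | 4-hydroxy-5-(4-methoxybenzoyl)-6-[2-(4-methoxyphenyl)ethyl]-2H-pyran-2-one | COc1ccc(CCc2oc(=O)cc(O)c2C(=O)c2ccc(OC)cc2)cc1 | intermediate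
7 | 4-methoxy-5-(4-methoxybenzoyl)-6-[2-(4-methoxyphenyl)ethyl]-2H-pyran-2-one | COc1ccc(CCc2oc(=O)cc(OC)c2C(=O)c2ccc(OC)cc2)cc1 | intermediate
8 | 3-(4-methoxyphenyl)propanenitrile | N#CCCc1ccc(OC)cc1 | starting material
9 | methyl 3-(4-methoxyphenyl)propanimidate hydrochloride | COC(=[NH2+])CCc1ccc(OC)cc1.[Cl-] | intermediate
10 | 1-methoxy-4-(3,3,3-trimethoxypropyl)benzene | COc1ccc(CCC(OC)(OC)OC)cc1 | intermediate
11 | 1-(3,3-dimethoxyprop-2-en-1-yl)-4-methoxybenzene | COC(OC)=CCc1ccc(OC)cc1 | intermediate
12 | 5,8,8-trimethoxy-6-(4-methoxybenzoyl)-7-(4-methoxybenzyl)-1-[2-(4-methoxyphenyl)ethyl]-2-oxabicyclo[2.2.2]oct-5-en-3-one (not isolated; mixture of racemic diastereomers, configuration not defined) | O=C1OC2(CCc3ccc(OC)cc3)C(Cc3ccc(OC)cc3)C(OC)(OC)C1C(OC)=C2C(=O)c1ccc(OC)cc1 | intermediate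
13 | [4,4,6-trimethoxy-3-(4-methoxybenzyl)-2-[2-(4-methoxyphenyl)ethyl]cyclohexa-1,5-dien-1-yl](4-methoxyphenyl)methanone (not isolated; racemic) | COC1=CC(OC)(OC)C(Cc2ccc(OC)cc2)C(CCc2ccc(OC)cc2)=C1C(=O)c1ccc(OC)cc1 | intermediate
14 | {2,4-dimethoxy-5-(4-methoxybenzyl)-6-[2-(4-methoxyphenyl)ethyl]phenyl}(4-methoxyphenyl)methanone | COc1ccc(CCc2c(Cc3ccc(OC)cc3)c(OC)cc(OC)c2C(=O)c2ccc(OC)cc2)cc1 | intermediate
15 | 1,5-dimethoxy-2,4-bis(4-methoxybenzyl)-3-[2-(4-methoxyphenyl)ethyl]benzene | COc1ccc(CCc2c(Cc3ccc(OC)cc3)c(OC)cc(OC)c2Cc2ccc(OC)cc2)cc1 | intermediate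
16 | 4,6-bis(4-hydroxybenzyl)-5-[2-(4-hydroxyphenyl)ethyl]benzene-1,3-diol | Oc1ccc(CCc2c(Cc3ccc(O)cc3)c(O)cc(O)c2Cc2ccc(O)cc2)cc1 | target

**Step count and risks**

Total step count: 9.
Longest linear sequence: 6 steps (steps 1, 2, 3, 7, 8, 9; the dienophile branch through steps 4, 5, 6, 7, 8, 9 is equally long).

Steps most likely to fail:

1. Step 7. The cycloaddition may be too slow. The 4-methoxy group feeds electron density into the diene, the aroyl group is forced out of the pyrone plane by its two neighbours, and bond formation at C6 creates a fully substituted centre. The ketene acetal could then oligomerise, or add at C6 without closing the ring. The fallback sets out from hydroxypyrone 6 and changes the oxygen substituent into a weak donor. Pivaloyl chloride and Et3N (CH2Cl2, 0 °C) should give the 4-pivaloyloxy pyrone F1. Heating F1 with 11 in toluene should lead, through the pivalate-bearing bridged lactone F2 and the pivalate-bearing cyclohexadiene F3, to the aryl pivalate F4. Transesterification with K2CO3 in MeOH should free the ortho-hydroxybenzophenone F5, and MeI with K2CO3 in acetone should methylate it to 14, where the route is rejoined.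

2. Step 2. Ring closure could take place through the enol oxygen of the anisoyl ketone, which would give the isomeric 6-aryl-5-acyl pyrone; O-acylation and oligomer formation could also compete. The fallback sets out from ester 2 and uses an ester as the activating group, so that only one enol oxygen can lactonise. Crossed Claisen condensation of 2 with the lithium enolate of methyl acetate (LiN(iPr)2, THF, −78 °C) should give the β-keto ester F6. Malonyl dichloride should convert it, through the C-acylated acid chloride F7, into the 4-hydroxypyrone ester F8, and Me2SO4 with K2CO3 into the 4-methoxypyrone ester F9. Cycloaddition of F9 with 11 should give, through the ester-bearing bridged lactone F10 and the ester-bearing cyclohexadiene F11, the pentasubstituted methyl benzoate F12. LiAlH4 in THF should reduce it to the benzyl alcohol F13. Acid-catalysed Friedel–Crafts benzylation of anisole (anisole as solvent, catalytic CF3CO2H, 25 °C) should then deliver 15 directly, so the route is rejoined after step 8.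

3. Step 6. Dealcoholation may stop short of completion, and the ketene acetal may be lost through hydrolysis to ester 2 or acid-induced oligomerisation during distillation and storage. The fallback sets out from orthoester 10 and never isolates the ketene acetal. Pyrone 7 is heated with an excess of 10 and a catalytic amount of pivalic acid at 180–200 °C while methanol is allowed to distil. Compound 11 is then formed in low stationary concentration and consumed by the cycloaddition as in step 7, and the route is rejoined at 14. This fallback makes no new compound (F0).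

**Further compounds**

F1 | step 7 | 5-(4-methoxybenzoyl)-6-[2-(4-methoxyphenyl)ethyl]-2-oxo-2H-pyran-4-yl 2,2-dimethylpropanoate | COc1ccc(CCc2oc(=O)cc(OC(=O)C(C)(C)C)c2C(=O)c2ccc(OC)cc2)cc1
F2 | step 7 | 8,8-dimethoxy-6-(4-methoxybenzoyl)-7-(4-methoxybenzyl)-1-[2-(4-methoxyphenyl)ethyl]-3-oxo-2-oxabicyclo[2.2.2]oct-5-en-5-yl 2,2-dimethylpropanoate | O=C1OC2(CCc3ccc(OC)cc3)C(Cc3ccc(OC)cc3)C(OC)(OC)C1C(OC(=O)C(C)(C)C)=C2C(=O)c1ccc(OC)cc1
F3 | step 7 | 3,3-dimethoxy-6-(4-methoxybenzoyl)-4-(4-methoxybenzyl)-5-[2-(4-methoxyphenyl)ethyl]cyclohexa-1,5-dien-1-yl 2,2-dimethylpropanoate | CC(C)(C)C(=O)OC1=CC(OC)(OC)C(Cc2ccc(OC)cc2)C(CCc2ccc(OC)cc2)=C1C(=O)c1ccc(OC)cc1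
F4 | step 7 | 5-methoxy-2-(4-methoxybenzoyl)-4-(4-methoxybenzyl)-3-[2-(4-methoxyphenyl)ethyl]phenyl 2,2-dimethylpropanoate | COc1ccc(CCc2c(Cc3ccc(OC)cc3)c(OC)cc(OC(=O)C(C)(C)C)c2C(=O)c2ccc(OC)cc2)cc1
F5 | step 7 | {2-hydroxy-4-methoxy-5-(4-methoxybenzyl)-6-[2-(4-methoxyphenyl)ethyl]phenyl}(4-methoxyphenyl)methanone | COc1ccc(CCc2c(Cc3ccc(OC)cc3)c(OC)cc(O)c2C(=O)c2ccc(OC)cc2)cc1
F6 | step 2 | methyl 5-(4-methoxyphenyl)-3-oxopentanoate | COC(=O)CC(=O)CCc1ccc(OC)cc1
F7 | step 2 | methyl 2-(3-chloro-3-oxopropanoyl)-5-(4-methoxyphenyl)-3-oxopentanoate | COC(=O)C(C(=O)CC(=O)Cl)C(=O)CCc1ccc(OC)cc1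
F8 | step 2 | methyl 4-hydroxy-6-[2-(4-methoxyphenyl)ethyl]-2-oxo-2H-pyran-5-carboxylate | COC(=O)c1c(O)cc(=O)oc1CCc1ccc(OC)cc1
F9 | step 2 | methyl 4-methoxy-6-[2-(4-methoxyphenyl)ethyl]-2-oxo-2H-pyran-5-carboxylate | COC(=O)c1c(OC)cc(=O)oc1CCc1ccc(OC)cc1
F10 | step 2 | methyl 5,8,8-trimethoxy-7-(4-methoxybenzyl)-1-[2-(4-methoxyphenyl)ethyl]-3-oxo-2-oxabicyclo[2.2.2]oct-5-ene-6-carboxylate | O=C1OC2(CCc3ccc(OC)cc3)C(Cc3ccc(OC)cc3)C(OC)(OC)C1C(OC)=C2C(=O)OC
F11 | step 2 | methyl 4,4,6-trimethoxy-3-(4-methoxybenzyl)-2-[2-(4-methoxyphenyl)ethyl]cyclohexa-1,5-diene-1-carboxylate | COC(=O)C1=C(CCc2ccc(OC)cc2)C(Cc2ccc(OC)cc2)C(OC)(OC)C=C1OC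
F12 | step 2 | methyl 2,4-dimethoxy-5-(4-methoxybenzyl)-6-[2-(4-methoxyphenyl)ethyl]benzoate | COC(=O)c1c(OC)cc(OC)c(Cc2ccc(OC)cc2)c1CCc1ccc(OC)cc1
F13 | step 2 | {2,4-dimethoxy-5-(4-methoxybenzyl)-6-[2-(4-methoxyphenyl)ethyl]phenyl}methanol | OCc1c(OC)cc(OC)c(Cc2ccc(OC)cc2)c1CCc1ccc(OC)cc1
F0 | step 6 | none | none
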